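You asked for a quick number, and my decision is to rank these flasks on one clock, not on their temperatures.

    intermediate → product (k1 = 6.1 × 10⁻⁵ s⁻¹, Ea1 = 89.0 kJ mol⁻¹)
    substrate + reagent → intermediate + by-product (k2 = 0.0012 L mol⁻¹ s⁻¹, Ea2 = 65.0 kJ mol⁻¹)
    (constants at 25 °C)

| flask | substrate | reagent | temperature | time | remark |
|---|---|---|---|---|---|
| Sunday's | 10 mM | 20.0 mM | 25 °C | 12 h |  |
| Monday's | 10 mM | 20.0 mM | 50 °C | 12 h |  |
| Thursday's | 10 mM | 20.0 mM |  | 12 h | at 50 °C until 2.5 h, from then on at 25 °C |

- the flask that comes out highest in amount of product, in percent of the substrate charged, or "all alike" when all lie within 1.5 percentage points (Sunday's / Monday's / Thursday's / all alike)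
- product at the end, in percent of the substrate charged, Sunday's
- product at the end, in percent of the substrate charged, Monday's
- product at the end, in percent of the substrate charged, Thursday's

- the constants hold at 25 °C; other temperatures follow from the activation energies

**Two lags.** Treat each flask as two first-order stages in series. Intake, substrate meeting reagent, has the time constant τ = 1/(k·c), where k is its rate constant (0.0012 L mol⁻¹ s⁻¹) and c the reagent charge. That gives 11.6 h at 25 °C, a pseudo-first-order figure for the start, with the reagent at its charge. The second stage, intermediate to product, has the time constant L, the inverse of its rate constant: 4.55 h. Intake is the slower, so I take it as the rate-limiting step. At 50 °C the two become 1.53 h and 0.283 h, and intake stays the slower, so on these starting figures control does not change hands.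

**The clock.** Intake speeds up by a factor of 7.6 from 25 °C to 50 °C, so I count an hour at 50 °C as that many intake hours at 25 °C. A lag in series means that the product at the end is roughly the substrate converted one L earlier, with L taken at the closing temperature. Thursday's has 24.0 h of θ, the intake hours reckoned at 25 °C and stopped one L before the end. Sunday's has 7.45 h and Monday's 89.1 h.

**My number.** Reagent falls as it works, so I use the second-order integral. With a the substrate charge, the product share is one minus (c−a)/(c·exp((c−a)kθ)−a). That gives 43.1 % for Sunday's, 98.9 % for Monday's and 78.4 % for Thursday's. My pick is Monday's.

**Your forecast.** It names Monday's, with 42 %, 98.9 % and 78 % in the same order, and says of Thursday's “so it lands between the other two”. On Sunday's, mine stands higher.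

**The run.** The simulation gives Monday's highest, with 41.7 %, 98.9 % and 78.2 %. Thursday's is not at rest: at the end it holds 17 % of its substrate and 59 % of its reagent. By 120 h its θ reaches 132 h, which reckons to 99.8 %, and the computed value is 99.8 %. Sunday's then stands at 99.6 % and Monday's at 100 %, a spread of 0.40 percentage points, inside the margin.

**A neighbour.** A neighbour of Thursday's charged with 34 mM of reagent keeps the same θ, and the formula with that charge gives 94.0 %. The simulation gives 93.6 %.

(The constants used here were chosen freely; no experiment stands behind them.)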